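## Retrosynthetic overview

1. The 4-methoxybenzoate goes on last, by acylating the secondary allylic hydroxyl of the bicyclic diol; the tertiary hydroxyl stays free.
2. The seven-membered ring is the second and last ring formed, by ring-closing metathesis (vinyl + isopropenyl) on a cyclopentane that already carries all four stereocentres; the five-membered ring is bought as 3-ethoxycyclopent-2-en-1-one.
3. The tertiary carbinol comes from isopropyl addition to the cyclopentanone carbonyl.
4. Key C–C bond (ring-fusion CH to carbinol CH): intermolecular anti-aldol between acrolein and the regiodefined enolate of (S)-3-methyl-3-(3-methylbut-3-enyl)cyclopentanone.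
5. That enolate comes from copper-catalysed asymmetric conjugate methylation of 3-(3-methylbut-3-enyl)cyclopent-2-enone, made from the isoprenol-derived Grignard reagent and the vinylogous ester.

Assumption: the ligand enantiomer in step 3 is the one found (chiral GC of a hydrolysed sample) to give the (S) quaternary carbon, and the roughly 90% ee of that step is raised to >99% by recrystallising the diol of step 8 or the final ester.

## Route

Step 1
Reactants: 1 3-methylbut-3-en-1-ol
Product: 2 4-bromo-2-methylbut-1-ene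
Conditions: PPh3, CBr4, CH2Cl2, 0 °C → rt
Reagents that add atoms: tetrabromomethane, BrC(Br)(Br)Br
Why: Appel reaction, in which bromide displaces the alkoxyphosphonium group at a primary carbon (SN2) under neutral conditions that leave the 1,1-disubstituted alkene untouched, with no stereocentre involved.

Step 2
Reactants: 2 4-bromo-2-methylbut-1-ene; 3 3-ethoxycyclopent-2-en-1-one
Product: 6 3-(3-methylbut-3-en-1-yl)cyclopent-2-en-1-one, via Grignard reagent 4 (not isolated), via magnesium alkoxide adduct 5 (not isolated)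
Conditions: Mg, THF, 40 °C; then 3, THF, 0 °C; then 1 M aq HCl, 0 °C → rt
Reagents that add atoms: water, O
Why: Stork–Danheiser sequence, in which 1,2-addition of the Grignard reagent to the vinylogous ester and acid hydrolysis of the enol ether with loss of the tertiary hydroxyl transpose the carbonyl to give the 3-alkyl enone, leaving no stereocentre.

Step 3
Reactants: 6 3-(3-methylbut-3-en-1-yl)cyclopent-2-en-1-one
Product: 8 (S)-triethyl{[3-methyl-3-(3-methylbut-3-en-1-yl)cyclopent-1-en-1-yl]oxy}silane, via dimethylaluminium enolate 7 (not isolated)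
Conditions: Me3Al, copper thiophene-2-carboxylate Cu(O2CC4H3S) (5 mol %), chiral phosphoramidite L* [O,O'-(biphenyl-2,2'-diyl) N,N-bis(1-(naphthalen-2-yl)ethyl)phosphoramidite, one enantiomer] (10 mol %), Et2O, −30 °C; then TESOTf, THF, −30 → 0 °C
Reagents that add atoms: trimethylaluminium, C[Al](C)C; triethylsilyl trifluoromethanesulfonate, CC[Si](CC)(CC)OS(=O)(=O)C(F)(F)F
Why: Copper-catalysed asymmetric conjugate addition, in which the chiral copper–phosphoramidite species transfers methyl from Me3Al to the Re face of C3 (ligand control) to set the (S) quaternary carbon, and O-silylation of the aluminium enolate stores the enolate regiochemistry for the aldol.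

Step 4
Reactants: 8 (S)-triethyl{[3-methyl-3-(3-methylbut-3-en-1-yl)cyclopent-1-en-1-yl]oxy}silane; 9 acrolein (prop-2-enal)
Product: 12 (2S,3S)-2-[(1S)-1-hydroxyprop-2-en-1-yl]-3-methyl-3-(3-methylbut-3-en-1-yl)cyclopentan-1-one, via lithium enolate 10 (not isolated), via chlorozinc enolate 11 (not isolated)
Conditions: MeLi, THF, 0 °C → rt; ZnCl2, −78 °C; then 9, −78 °C; aq NH4Cl, chromatography
Reagents that add atoms: none
Why: Intermolecular aldol addition forming the key C–C bond, in which Si→Li→Zn exchange gives the regiodefined E-enolate that adds 1,2 to acrolein through a chair Zimmerman–Traxler transition state (anti aldol, setting 1S at the carbinol) on the enolate face opposite the larger butenyl chain of the neighbouring quaternary carbon (setting 2S, new chain cis to the methyl group), minor isomers being removed by chromatography.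

Step 5
Reactants: 12 (2S,3S)-2-[(1S)-1-hydroxyprop-2-en-1-yl]-3-methyl-3-(3-methylbut-3-en-1-yl)cyclopentan-1-one
Product: 13 (2S,3S)-2-[(1S)-1-(tert-butyldimethylsilyloxy)prop-2-en-1-yl]-3-methyl-3-(3-methylbut-3-en-1-yl)cyclopentan-1-one
Conditions: TBSOTf, 2,6-lutidine, CH2Cl2, −78 °C
Reagents that add atoms: tert-butyldimethylsilyl trifluoromethanesulfonate, CC(C)(C)[Si](C)(C)OS(=O)(=O)C(F)(F)F
Why: O-silylation with a silyl triflate and a hindered weak base at low temperature is faster than enolisation or retro-aldol cleavage, masks the carbinol against the organometallic of the next step and touches no stereocentre.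

Step 6
Reactants: 13 (2S,3S)-2-[(1S)-1-(tert-butyldimethylsilyloxy)prop-2-en-1-yl]-3-methyl-3-(3-methylbut-3-en-1-yl)cyclopentan-1-one
Product: 14 (1R,2S,3S)-2-[(1S)-1-(tert-butyldimethylsilyloxy)prop-2-en-1-yl]-3-methyl-3-(3-methylbut-3-en-1-yl)-1-(propan-2-yl)cyclopentan-1-ol
Conditions: iPrMgCl, anhydrous CeCl3, THF, −78 → 0 °C
Reagents that add atoms: isopropylmagnesium chloride, CC(C)[Mg]Cl
Why: Organocerium 1,2-addition (Imamoto conditions), whose low basicity suppresses enolisation and reduction of the hindered ketone, with isopropyl entering on the carbonyl face anti to the bulky silyloxyallyl substituent of the adjacent carbon, which sets the 1R carbinol with OH cis to that substituent.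

Step 7
Reactants: 14 (1R,2S,3S)-2-[(1S)-1-(tert-butyldimethylsilyloxy)prop-2-en-1-yl]-3-methyl-3-(3-methylbut-3-en-1-yl)-1-(propan-2-yl)cyclopentan-1-ol
Product: 15 (3R,3aS,4S,8aS)-4-(tert-butyldimethylsilyloxy)-6,8a-dimethyl-3-(propan-2-yl)-1,2,3,3a,4,7,8,8a-octahydroazulen-3-ol
Conditions: second-generation Grubbs catalyst RuCl2(=CHPh)(PCy3)(H2IMes) (5–10 mol %), toluene (0.005 M), 80 °C
Reagents that add atoms: none
Why: Ring-closing olefin metathesis between the vinyl group and the 1,1-disubstituted alkene, driven by loss of ethene, closes the seven-membered ring as its trisubstituted alkene, and because the two tethers are trans on the cyclopentane the trans ring fusion follows with no new stereocentre.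

Step 8
Reactants: 15 (3R,3aS,4S,8aS)-4-(tert-butyldimethylsilyloxy)-6,8a-dimethyl-3-(propan-2-yl)-1,2,3,3a,4,7,8,8a-octahydroazulen-3-ol
Product: 16 (3R,3aS,4S,8aS)-6,8a-dimethyl-3-(propan-2-yl)-1,2,3,3a,4,7,8,8a-octahydroazulene-3,4-diol
Conditions: TBAF, THF, rt → 45 °C; recrystallise
Reagents that add atoms: none
Why: Fluoride-mediated desilylation (strong Si–F bond) frees the secondary allylic alcohol under non-acidic conditions that spare the tertiary alcohol and the allylic system, the C–O bond and its configuration being untouched.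

Step 9
Reactants: 16 (3R,3aS,4S,8aS)-6,8a-dimethyl-3-(propan-2-yl)-1,2,3,3a,4,7,8,8a-octahydroazulene-3,4-diol; 17 4-methoxybenzoyl chloride
Product: 18 (3R,3aS,4S,8aS)-3-hydroxy-6,8a-dimethyl-3-(propan-2-yl)-1,2,3,3a,4,7,8,8a-octahydroazulen-4-yl 4-methoxybenzoate
Conditions: pyridine, DMAP (cat.), CH2Cl2, 0 °C → rt
Reagents that add atoms: none
Why: DMAP-catalysed acylation (nucleophilic catalysis) occurs only at the secondary allylic hydroxyl, the tertiary hydroxyl being too hindered, and proceeds with retention because the C–O bond is not broken.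

## Compound list

1 | 3-methylbut-3-en-1-ol | C=C(C)CCO | starting material
2 | 4-bromo-2-methylbut-1-ene | C=C(C)CCBr | intermediate
3 | 3-ethoxycyclopent-2-en-1-one | CCOC1=CC(=O)CC1 | starting material
4 | (3-methylbut-3-en-1-yl)magnesium bromide (in flask) | C=C(C)CC[Mg]Br | intermediate
5 | bromomagnesium 3-ethoxy-1-(3-methylbut-3-en-1-yl)cyclopent-2-en-1-olate (racemic, in flask) | CCOC1=CC(CCC(C)=C)(O[Mg]Br)CC1 | intermediate
6 | 3-(3-methylbut-3-en-1-yl)cyclopent-2-en-1-one | O=C1C=C(CCC(C)=C)CC1 | intermediate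
7 | dimethylaluminium (S)-3-methyl-3-(3-methylbut-3-en-1-yl)cyclopent-1-en-1-olate (in flask) | C[Al](C)OC1=C[C@@](C)(CCC(C)=C)CC1 | intermediate
8 | (S)-triethyl{[3-methyl-3-(3-methylbut-3-en-1-yl)cyclopent-1-en-1-yl]oxy}silane | CC[Si](CC)(CC)OC1=C[C@@](C)(CCC(C)=C)CC1 | intermediate
9 | acrolein (prop-2-enal) | C=CC=O | starting material
10 | lithium (S)-3-methyl-3-(3-methylbut-3-en-1-yl)cyclopent-1-en-1-olate (in flask) | [Li]OC1=C[C@@](C)(CCC(C)=C)CC1 | intermediate
11 | chlorozinc (S)-3-methyl-3-(3-methylbut-3-en-1-yl)cyclopent-1-en-1-olate (in flask) | Cl[Zn]OC1=C[C@@](C)(CCC(C)=C)CC1 | intermediate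
12 | (2S,3S)-2-[(1S)-1-hydroxyprop-2-en-1-yl]-3-methyl-3-(3-methylbut-3-en-1-yl)cyclopentan-1-one | O[C@@H](C=C)[C@H]1C(=O)CC[C@]1(C)CCC(C)=C | intermediate
13 | (2S,3S)-2-[(1S)-1-(tert-butyldimethylsilyloxy)prop-2-en-1-yl]-3-methyl-3-(3-methylbut-3-en-1-yl)cyclopentan-1-one | CC(C)(C)[Si](C)(C)O[C@@H](C=C)[C@H]1C(=O)CC[C@]1(C)CCC(C)=C | intermediate
14 | (1R,2S,3S)-2-[(1S)-1-(tert-butyldimethylsilyloxy)prop-2-en-1-yl]-3-methyl-3-(3-methylbut-3-en-1-yl)-1-(propan-2-yl)cyclopentan-1-ol | CC(C)(C)[Si](C)(C)O[C@@H](C=C)[C@H]1[C@](O)(C(C)C)CC[C@]1(C)CCC(C)=C | intermediate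
15 | (3R,3aS,4S,8aS)-4-(tert-butyldimethylsilyloxy)-6,8a-dimethyl-3-(propan-2-yl)-1,2,3,3a,4,7,8,8a-octahydroazulen-3-ol | CC(C)(C)[Si](C)(C)O[C@H]1C=C(C)CC[C@@]2(C)CC[C@@](O)(C(C)C)[C@H]12 | intermediate
16 | (3R,3aS,4S,8aS)-6,8a-dimethyl-3-(propan-2-yl)-1,2,3,3a,4,7,8,8a-octahydroazulene-3,4-diol | O[C@H]1C=C(C)CC[C@@]2(C)CC[C@@](O)(C(C)C)[C@H]12 | intermediate
17 | 4-methoxybenzoyl chloride | COc1ccc(C(Cl)=O)cc1 | starting material
18 | (3R,3aS,4S,8aS)-3-hydroxy-6,8a-dimethyl-3-(propan-2-yl)-1,2,3,3a,4,7,8,8a-octahydroazulen-4-yl 4-methoxybenzoate | COc1ccc(C(=O)O[C@H]2C=C(C)CC[C@@]3(C)CC[C@@](O)(C(C)C)[C@H]23)cc1 | target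

## Step count and risks

Total step count: 9. Longest linear sequence: 9 steps (1 → 18).

The three steps most likely to fail are steps 3, 4 and 6.

**Step 3.** Methyl transfer from Me3Al to a cyclopentenone is slower and usually less enantioselective than to six-membered enones, and the aluminium enolate must be silylated cleanly. The fallback reverses the roles of the two carbon groups, so that the chain rather than the methyl is introduced enantioselectively. It sets out from bromide 2, turned into Grignard reagent 4 as in step 2. Reagent 4 is added to purchased 3-methylcyclopent-2-en-1-one (CC1=CC(=O)CC1) with Cu(OTf)2 (3 mol %) and a chiral imidazolinium salt as N-heterocyclic carbene precursor in Et2O at −30 °C. This gives bromomagnesium (S)-3-methyl-3-(3-methylbut-3-en-1-yl)cyclopent-1-en-1-olate F1, which is silylated in the flask (TESCl, Et3N, DMPU) and so comes back to the route at 8.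

**Step 4.** The face selectivity at the enolate carbon rests only on methyl versus butenyl, and the anti:syn ratio at the carbinol may be low. Wrong-face isomers can only be removed by chromatography. The fallback moves control of the carbinol centre from the aldol to a reduction. It sets out from 8: the aldol is run with lithium enolate 10 alone (no zinc, −78 °C) and the carbinol epimers are not separated. The syn aldol (2S,3S)-2-[(1R)-1-hydroxyprop-2-en-1-yl]-3-methyl-3-(3-methylbut-3-en-1-yl)cyclopentan-1-one F2 is carried alongside 12 through the operations of steps 5 to 8, as follows.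

- Silylation gives (2S,3S)-2-[(1R)-1-(tert-butyldimethylsilyloxy)prop-2-en-1-yl]-3-methyl-3-(3-methylbut-3-en-1-yl)cyclopentan-1-one F3.
- Isopropyl addition gives (1R,2S,3S)-2-[(1R)-1-(tert-butyldimethylsilyloxy)prop-2-en-1-yl]-3-methyl-3-(3-methylbut-3-en-1-yl)-1-(propan-2-yl)cyclopentan-1-ol F4.
- Metathesis gives (3R,3aS,4R,8aS)-4-(tert-butyldimethylsilyloxy)-6,8a-dimethyl-3-(propan-2-yl)-1,2,3,3a,4,7,8,8a-octahydroazulen-3-ol F5.
- Desilylation gives (3R,3aS,4R,8aS)-6,8a-dimethyl-3-(propan-2-yl)-1,2,3,3a,4,7,8,8a-octahydroazulene-3,4-diol F6.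

The mixture of 16 and F6 is oxidised with MnO2 (CH2Cl2, rt) to the single enone (3R,3aR,8aS)-3-hydroxy-6,8a-dimethyl-3-(propan-2-yl)-2,3,3a,7,8,8a-hexahydroazulen-4(1H)-one F7. Hydroxyl-directed 1,2-reduction with Me4NBH(OAc)3 (MeCN/AcOH, −20 °C) delivers hydride from the face of the tertiary hydroxyl and returns the route to 16.

**Step 6.** A secondary organometallic must add to a ketone flanked by a branched α-substituent, so reduction, enolisation or no reaction are possible. The fallback sets out from ketone 13 and closes the seven-membered ring first (second-generation Grubbs catalyst, toluene, 80 °C). This gives (3aS,4S,8aS)-4-(tert-butyldimethylsilyloxy)-6,8a-dimethyl-2,3a,4,7,8,8a-hexahydroazulen-3(1H)-one F8. The smaller isopropenyl nucleophile, which has no β-hydride to give and can only be used once the metathesis is done, is then added (isopropenylmagnesium bromide, CeCl3, THF, −78 °C). It adds anti to the angular methyl group to give (3S,3aS,4S,8aS)-4-(tert-butyldimethylsilyloxy)-6,8a-dimethyl-3-(prop-1-en-2-yl)-1,2,3,3a,4,7,8,8a-octahydroazulen-3-ol F9. Selective hydrogenation of the 1,1-disubstituted alkene beside the trisubstituted ring alkene (RhCl(PPh3)3, H2, benzene, rt) comes back to the route at 15.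

## Further compounds

F1 | step 3 | bromomagnesium (S)-3-methyl-3-(3-methylbut-3-en-1-yl)cyclopent-1-en-1-olate | Br[Mg]OC1=C[C@@](C)(CCC(C)=C)CC1
F2 | step 4 | (2S,3S)-2-[(1R)-1-hydroxyprop-2-en-1-yl]-3-methyl-3-(3-methylbut-3-en-1-yl)cyclopentan-1-one | O[C@H](C=C)[C@H]1C(=O)CC[C@]1(C)CCC(C)=C
F3 | step 4 | (2S,3S)-2-[(1R)-1-(tert-butyldimethylsilyloxy)prop-2-en-1-yl]-3-methyl-3-(3-methylbut-3-en-1-yl)cyclopentan-1-one | CC(C)(C)[Si](C)(C)O[C@H](C=C)[C@H]1C(=O)CC[C@]1(C)CCC(C)=C
F4 | step 4 | (1R,2S,3S)-2-[(1R)-1-(tert-butyldimethylsilyloxy)prop-2-en-1-yl]-3-methyl-3-(3-methylbut-3-en-1-yl)-1-(propan-2-yl)cyclopentan-1-ol | CC(C)(C)[Si](C)(C)O[C@H](C=C)[C@H]1[C@](O)(C(C)C)CC[C@]1(C)CCC(C)=C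
F5 | step 4 | (3R,3aS,4R,8aS)-4-(tert-butyldimethylsilyloxy)-6,8a-dimethyl-3-(propan-2-yl)-1,2,3,3a,4,7,8,8a-octahydroazulen-3-ol | CC(C)(C)[Si](C)(C)O[C@@H]1C=C(C)CC[C@@]2(C)CC[C@@](O)(C(C)C)[C@H]12
F6 | step 4 | (3R,3aS,4R,8aS)-6,8a-dimethyl-3-(propan-2-yl)-1,2,3,3a,4,7,8,8a-octahydroazulene-3,4-diol | O[C@@H]1C=C(C)CC[C@@]2(C)CC[C@@](O)(C(C)C)[C@H]12
F7 | step 4 | (3R,3aR,8aS)-3-hydroxy-6,8a-dimethyl-3-(propan-2-yl)-2,3,3a,7,8,8a-hexahydroazulen-4(1H)-one | O=C1C=C(C)CC[C@@]2(C)CC[C@@](O)(C(C)C)[C@H]12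
F8 | step 6 | (3aS,4S,8aS)-4-(tert-butyldimethylsilyloxy)-6,8a-dimethyl-2,3a,4,7,8,8a-hexahydroazulen-3(1H)-one | CC(C)(C)[Si](C)(C)O[C@H]1C=C(C)CC[C@@]2(C)CCC(=O)[C@H]12
F9 | step 6 | (3S,3aS,4S,8aS)-4-(tert-butyldimethylsilyloxy)-6,8a-dimethyl-3-(prop-1-en-2-yl)-1,2,3,3a,4,7,8,8a-octahydroazulen-3-ol | CC(C)(C)[Si](C)(C)O[C@H]1C=C(C)CC[C@@]2(C)CC[C@@](O)(C(C)=C)[C@H]12
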